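A rate read at 2 percent conversion is easily taken for the rate of the straight stretch of the curve, but a reaction that starts with a lag may still be climbing at that mark.

| setting | oak | maple | larch | ash | elm |
|---|---|---|---|---|---|
| starting material | 0.200 M | 0.200 M | 0.400 M | 0.200 M | 0.200 M |
| partner | 0.400 M | 1.20 M | 0.400 M | 0.400 M | 0.400 M |
| catalyst | 0.00200 M | 0.00200 M | 0.00200 M | 0.00100 M | 0.00200 M |
| time |  |  |  |  | 9.6 min |

- oak run (time / min: [target] / M): 0.27: 0.0031; 0.83: 0.0149; 1.6: 0.0310; 2.5: 0.0518; 3.6: 0.0723; 4.8: 0.0939
- maple run (time / min: [target] / M): 0.27: 0.0096; 0.83: 0.0438; 1.6: 0.0925; 2.5: 0.1395; 3.6: 0.1796; 4.8: 0.1952
- larch run (time / min: [target] / M): 0.27: 0.0044; 0.83: 0.0191; 1.6: 0.0393; 2.5: 0.0633; 3.6: 0.0873; 4.8: 0.1149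
- ash run (time / min: [target] / M): 0.27: 0.0031; 0.83: 0.0095; 1.6: 0.0180; 2.5: 0.0256; 3.6: 0.0407; 4.8: 0.0548

(standard deviation of a reading: 0.001 M)

- Overall: starting material + partner -> target, with catalyst as catalyst.
- Constant volume, constant temperature.
- Bound and free are read together.
- "The second partner" is partner.
- An order is taken over about fifteen percent of the charge, up and down.

- how the opening rate goes with [partner] round the charge of the oak run: the exponent of the rate at two percent of starting material gone to target
- how the opening rate goes with [starting material] round the charge of the oak run: the exponent of the rate at two percent of starting material gone to target (one fixed amount of target, the same in the runs compared)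
- target in the elm run at 9.6 min, as a share of the starting material charged

I read the table at the top of two columns, oak and maple. Between the second and third readings, oak climbs at 0.0209 M/min and maple at 0.0632 M/min. I call these the full rates. Their ratio, against the ratio of partner charges, gives an underlying exponent of 1.01.

Now the first row. At 0.27 min, oak's full rate would have made 0.00564 M, but oak shows 0.0031 M, which is less. So there is a lag (an induction period), as in the ramp response of a first-order system. Extending each straight stretch back to zero target gives 0.117 min for oak and 0.137 min for maple, and I take the mean, 0.127 min.

The quantity I carry is the lag amount: the target that the full rate would make in one lag, here 0.00266 M for oak. I compare it with the amount at the mark, 0.00400 M, and solve both ends. Far beyond the lag amount, the rate is the full rate, so the exponent stays whole. Far below it, the rate climbs linearly with time and the amount grows with time squared, so at a fixed amount the rate goes as the square root of the full rate, and the exponent falls to 0.5 of the underlying one. As my own join, I let the factor run from 0.5 to 1, passing midway where the two amounts are equal. Oak's mark is 1.50 lag amounts, so the factor is 0.800, and I commit to a partner exponent of 0.808.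

The forecast differs from this. It gives 0.97 for partner (range 0.8 to 1.1), on the ground that “Tripling partner triples the rate, so the order in partner is about 1.” It gives 0.32 for starting material (range 0.1 to 0.5) and 77% for elm (range 68% to 86%).

The flask gives 0.75 for partner, 0.21 for starting material and 77.1% for elm.

    active catalyst + starting material ⇌ catalyst-substrate complex, settled at all times (19.90 /M)
    catalyst-substrate complex + partner → target + active catalyst + by-product (61.20 /M/min)
    catalyst → active catalyst (4.734 /min)
    2 starting material ⇌ idle substrate dimer, settled at all times (23.30 /M)

The slowness of the conversion of catalyst into active catalyst pulls the partner exponent down: without that slowness, with all the catalyst active from the start, the exponent is 1.0, where the flask as it is gives 0.75. Taking the full rate as proportional to catalyst and the lag as oak's, the ash run has a lag amount of 0.00133 M, so the same mark is 3.00 lag amounts there and the factor in the ash run is 0.875. With the mean of the oak and ash factors as the exponent in catalyst, ash's rate over oak's, at equal target, comes to 0.560, and the ash run stands at 0.58.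

The runs were computed with constants of no real substance.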